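Rings are lettered A–E from the 2,4,6-trihydroxyphenoxy end. Central ring C is a hydroquinone with two further oxygens. Its two para oxygens, one between two C–H carbons and one between the two oxygen-bearing carbons, bind ring B and ring D at carbons that each carry a hydroxyl para to them. Keeping these two hydroxyls as formyl groups makes both carbons SNAr-active C–F sites. One pot then joins 2,6-dimethoxyhydroquinone first to an A–B and then to a D–E diaryl-ether fluoroaldehyde and delivers the complete permethylated skeleton. Baeyer–Villiger oxidation of both formyl groups and global demethylation finish the synthesis.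

Key step: step 10

Remark: the target has no stereogenic element, so it is made as the achiral compound; 3-fluoro-2-methoxyphenol and 4-fluoro-2,6-dimethoxybenzaldehyde are taken as catalogue building blocks.

Step 1
Reactants: 1 3-fluoro-2-methoxyphenol
Product: 2 4-fluoro-2-hydroxy-3-methoxybenzaldehyde
Conditions: MgCl2, Et3N, (CH2O)n, MeCN, reflux; aq. HCl work-up
Reagents that add atoms: paraformaldehyde (as formaldehyde), C=O
Why: Casnati–Skattebøl ortho-formylation through the magnesium phenoxide puts CHO only ortho to OH, and the single free ortho carbon lies para to fluorine.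

Step 2
Reactants: 2 4-fluoro-2-hydroxy-3-methoxybenzaldehyde
Product: 3 4-fluoro-2-hydroxy-5-iodo-3-methoxybenzaldehyde
Conditions: NIS, TsOH (cat.), MeCN, rt
Reagents that add atoms: N-iodosuccinimide, O=C1CCC(=O)N1I
Why: Electrophilic aromatic iodination is steered by the free phenol to its para carbon C-5, its only open ortho/para site, which is why the halogen is introduced before O-methylation.

Step 3
Reactants: 3 4-fluoro-2-hydroxy-5-iodo-3-methoxybenzaldehyde
Product: 4 4-fluoro-5-iodo-2,3-dimethoxybenzaldehyde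
Conditions: MeI, K2CO3, DMF, rt
Reagents that add atoms: iodomethane, CI
Why: Williamson O-methylation of the phenoxide at room temperature is far faster than any displacement of the aryl fluoride.

Step 4
Reactants: 4 4-fluoro-5-iodo-2,3-dimethoxybenzaldehyde
Product: 5 2-(4-fluoro-5-iodo-2,3-dimethoxyphenyl)-1,3-dioxolane
Conditions: HOCH2CH2OH, TsOH (cat.), toluene, reflux, Dean–Stark
Reagents that add atoms: ethylene glycol, OCCO
Why: Acid-catalysed acetalisation switches off the formyl activation, so the fluorine cannot be displaced by the phenoxide of the next step and no free aldehyde meets hot base.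

Step 5
Reactants: 5 2-(4-fluoro-5-iodo-2,3-dimethoxyphenyl)-1,3-dioxolane; 6 2,4,6-trimethoxyphenol
Product: 8 4-fluoro-2,3-dimethoxy-5-(2,4,6-trimethoxyphenoxy)benzaldehyde (A–B fluoroaldehyde), via dioxolane diaryl ether 7 (not isolated)
Conditions: CuI (10 mol%), picolinic acid (20 mol%), K3PO4, degassed DMSO, 90 °C; then 2 M HCl, THF, rt
Reagents that add atoms: water, O
Why: Ullmann-type Cu(I)/picolinate C–O coupling of the aryl iodide accepts the doubly ortho-substituted phenol while the unactivated C–F stays intact, and aqueous acid then hydrolyses the electron-rich aryl acetal.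

Step 6
Reactants: 9 4-fluoro-2,6-dimethoxybenzaldehyde
Product: 10 4-fluoro-3-iodo-2,6-dimethoxybenzaldehyde
Conditions: NIS (1.0 equiv), TFA, MeCN, rt to 50 °C
Reagents that add atoms: N-iodosuccinimide, O=C1CCC(=O)N1I
Why: Electrophilic aromatic iodination can only occur at C-3 (equivalent to C-5), which is ortho to one methoxy and para to the other, and one equivalent of reagent limits di-iodination.

Step 7
Reactants: 10 4-fluoro-3-iodo-2,6-dimethoxybenzaldehyde
Product: 11 2-(4-fluoro-3-iodo-2,6-dimethoxyphenyl)-1,3-dioxolane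
Conditions: HOCH2CH2OH, TsOH (cat.), toluene, reflux, Dean–Stark
Reagents that add atoms: ethylene glycol, OCCO
Why: Acetalisation masks the aldehyde for the same reason as in step 4, leaving the C–I bond as the only reactive site for phenoxide under copper catalysis.

Step 8
Reactants: 11 2-(4-fluoro-3-iodo-2,6-dimethoxyphenyl)-1,3-dioxolane; 12 3,4,5-trimethoxyphenol
Product: 14 4-fluoro-2,6-dimethoxy-3-(3,4,5-trimethoxyphenoxy)benzaldehyde (D–E fluoroaldehyde), via dioxolane diaryl ether 13 (not isolated)
Conditions: CuI (10 mol%), picolinic acid (20 mol%), K3PO4, degassed DMSO, 90 °C; then 2 M HCl, THF, rt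
Reagents that add atoms: water, O
Why: The same Ullmann-type C–O coupling joins the unhindered electron-rich phenol to the iodide flanked by F and OMe, and the acidic work-up releases the aldehyde.

Step 9
Reactants: 15 2,6-dimethoxy-1,4-benzoquinone
Product: 16 2,6-dimethoxybenzene-1,4-diol
Conditions: Na2S2O4, EtOAc/H2O, rt, Ar
Reagents that add atoms: none
Why: Dithionite reduces the quinone to the hydroquinone by two-electron, two-proton transfer, and the product is used at once because it reoxidises in air.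

Step 10
Reactants: 16 2,6-dimethoxybenzene-1,4-diol; 8 4-fluoro-2,3-dimethoxy-5-(2,4,6-trimethoxyphenoxy)benzaldehyde; 14 4-fluoro-2,6-dimethoxy-3-(3,4,5-trimethoxyphenoxy)benzaldehyde
Product: 18 4-{4-[4-formyl-3,5-dimethoxy-2-(3,4,5-trimethoxyphenoxy)phenoxy]-3,5-dimethoxyphenoxy}-2,3-dimethoxy-5-(2,4,6-trimethoxyphenoxy)benzaldehyde (permethylated pentamer dialdehyde), via monoaryl ether phenol 17 (not isolated)
Conditions: 8 (1.0 equiv), Cs2CO3 (1.05 equiv), degassed DMSO, 90 °C; then 14 (1.15 equiv), Cs2CO3 (1.5 equiv), 120 °C, Ar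
Reagents that add atoms: none
Why: Each C–O bond forms by addition–elimination, in which a phenoxide adds to the C–F carbon, the para formyl group stabilises the Meisenheimer adduct and fluoride leaves. This is the established diaryl ether synthesis from phenoxides and 4-fluorobenzaldehydes, run twice in sequence on the two oxygens of one hydroquinone; no ring is closed and no stereocentre is formed. The selectivity needed is which oxygen meets which fluoride. The first equivalent of base gives mainly the phenoxide at the 4-OH of 16 (between two C–H), the more acidic and only unhindered oxygen, and the C–F of 8, flanked by OMe and the bulky aryloxy group, can accept only this oxygen, since attack by the flanked 1-O would demand a tetra-ortho-substituted ether. The remaining flanked phenoxide of 17 is then formed with more base and is matched at higher temperature with the less encumbered C–F of 14, which has one ortho hydrogen. Rigorous exclusion of oxygen keeps the hydroquinone and the intermediate phenoxide from reverting to quinone.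

Step 11
Reactants: 18 permethylated pentamer dialdehyde
Product: 20 4-{4-[4-hydroxy-3,5-dimethoxy-2-(3,4,5-trimethoxyphenoxy)phenoxy]-3,5-dimethoxyphenoxy}-2,3-dimethoxy-5-(2,4,6-trimethoxyphenoxy)phenol (bis-phenol), via bis-formate 19 (not isolated)
Conditions: mCPBA (3 equiv), CH2Cl2, 0 °C to rt; aq. Na2S2O3/NaHCO3 wash; then K2CO3 (cat.), MeOH, rt, Ar
Reagents that add atoms: mCPBA, OOC(=O)c1cccc(Cl)c1
Why: In this Baeyer–Villiger (Dakin-type) oxidation the oxygen-rich aryl groups migrate in preference to hydrogen in the Criegee adduct, giving aryl formates that shield the new phenols from peracid until they are methanolysed.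

Step 12
Reactants: 20 bis-phenol dodecamethyl ether
Product: 21 4-{4-[3,4,5-trihydroxy-2-(3,4,5-trihydroxyphenoxy)phenoxy]-3,5-dihydroxyphenoxy}-5-(2,4,6-trihydroxyphenoxy)benzene-1,2,3-triol (CNP0273977.0)
Conditions: BBr3 (excess), CH2Cl2, −78 °C to rt, Ar; then H2O, 0 °C
Reagents that add atoms: none
Why: Boron tribromide cleaves aryl methyl ethers by O–B coordination and bromide attack at methyl without touching diaryl ether bonds, and hydrolysis of the aryl borates should release all fourteen phenols.

Compound list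
1 | 3-fluoro-2-methoxyphenol | COc1c(O)cccc1F | starting material
2 | 4-fluoro-2-hydroxy-3-methoxybenzaldehyde | O=Cc1ccc(F)c(OC)c1O | intermediate
3 | 4-fluoro-2-hydroxy-5-iodo-3-methoxybenzaldehyde | O=Cc1cc(I)c(F)c(OC)c1O | intermediate
4 | 4-fluoro-5-iodo-2,3-dimethoxybenzaldehyde | O=Cc1cc(I)c(F)c(OC)c1OC | intermediate
5 | 2-(4-fluoro-5-iodo-2,3-dimethoxyphenyl)-1,3-dioxolane | COc1c(C2OCCO2)cc(I)c(F)c1OC | intermediate
6 | 2,4,6-trimethoxyphenol | COc1cc(OC)c(O)c(OC)c1 | starting material
7 | 2-[4-fluoro-2,3-dimethoxy-5-(2,4,6-trimethoxyphenoxy)phenyl]-1,3-dioxolane | COc1cc(OC)c(Oc2cc(C3OCCO3)c(OC)c(OC)c2F)c(OC)c1 | intermediate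
8 | 4-fluoro-2,3-dimethoxy-5-(2,4,6-trimethoxyphenoxy)benzaldehyde | O=Cc1cc(Oc2c(OC)cc(OC)cc2OC)c(F)c(OC)c1OC | intermediate
9 | 4-fluoro-2,6-dimethoxybenzaldehyde | COc1cc(F)cc(OC)c1C=O | starting material
10 | 4-fluoro-3-iodo-2,6-dimethoxybenzaldehyde | COc1cc(F)c(I)c(OC)c1C=O | intermediate
11 | 2-(4-fluoro-3-iodo-2,6-dimethoxyphenyl)-1,3-dioxolane | COc1cc(F)c(I)c(OC)c1C2OCCO2 | intermediate
12 | 3,4,5-trimethoxyphenol | COc1cc(O)cc(OC)c1OC | starting material
13 | 2-[4-fluoro-2,6-dimethoxy-3-(3,4,5-trimethoxyphenoxy)phenyl]-1,3-dioxolane | COc1cc(F)c(Oc2cc(OC)c(OC)c(OC)c2)c(OC)c1C3OCCO3 | intermediate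
14 | 4-fluoro-2,6-dimethoxy-3-(3,4,5-trimethoxyphenoxy)benzaldehyde | O=Cc1c(OC)cc(F)c(Oc2cc(OC)c(OC)c(OC)c2)c1OC | intermediate
15 | 2,6-dimethoxy-1,4-benzoquinone | COC1=CC(=O)C=C(OC)C1=O | starting material
16 | 2,6-dimethoxybenzene-1,4-diol | COc1cc(O)cc(OC)c1O | intermediate
17 | 4-(4-hydroxy-3,5-dimethoxyphenoxy)-2,3-dimethoxy-5-(2,4,6-trimethoxyphenoxy)benzaldehyde | COc1cc(OC)c(Oc2cc(C=O)c(OC)c(OC)c2Oc2cc(OC)c(O)c(OC)c2)c(OC)c1 | intermediate
18 | 4-{4-[4-formyl-3,5-dimethoxy-2-(3,4,5-trimethoxyphenoxy)phenoxy]-3,5-dimethoxyphenoxy}-2,3-dimethoxy-5-(2,4,6-trimethoxyphenoxy)benzaldehyde | COc1cc(OC)c(Oc2cc(C=O)c(OC)c(OC)c2Oc2cc(OC)c(Oc3cc(OC)c(C=O)c(OC)c3Oc3cc(OC)c(OC)c(OC)c3)c(OC)c2)c(OC)c1 | intermediate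
19 | 4-{3,5-dimethoxy-4-[4-(formyloxy)-3,5-dimethoxy-2-(3,4,5-trimethoxyphenoxy)phenoxy]phenoxy}-2,3-dimethoxy-5-(2,4,6-trimethoxyphenoxy)phenyl formate | COc1cc(OC)c(Oc2cc(OC=O)c(OC)c(OC)c2Oc2cc(OC)c(Oc3cc(OC)c(OC=O)c(OC)c3Oc3cc(OC)c(OC)c(OC)c3)c(OC)c2)c(OC)c1 | intermediate
20 | 4-{4-[4-hydroxy-3,5-dimethoxy-2-(3,4,5-trimethoxyphenoxy)phenoxy]-3,5-dimethoxyphenoxy}-2,3-dimethoxy-5-(2,4,6-trimethoxyphenoxy)phenol | COc1cc(OC)c(Oc2cc(O)c(OC)c(OC)c2Oc2cc(OC)c(Oc3cc(OC)c(O)c(OC)c3Oc3cc(OC)c(OC)c(OC)c3)c(OC)c2)c(OC)c1 | intermediate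
21 | 4-{4-[3,4,5-trihydroxy-2-(3,4,5-trihydroxyphenoxy)phenoxy]-3,5-dihydroxyphenoxy}-5-(2,4,6-trihydroxyphenoxy)benzene-1,2,3-triol | Oc1cc(O)c(Oc2cc(O)c(O)c(O)c2Oc2cc(O)c(Oc3cc(O)c(O)c(O)c3Oc3cc(O)c(O)c(O)c3)c(O)c2)c(O)c1 | target

Total step count: 12. Longest linear sequence: 8 steps (steps 1–5, then 10–12).

Steps most likely to fail

Step 10. The second substitution may stall at the flanked, doubly ortho-substituted phenoxide while the electron-rich phenoxides are lost to oxidation, or the two oxygens may be arylated in the wrong order. The fallback sets out from 16 and fixes the order with a protecting group. Selective acetalisation of the unhindered hydroxyl (MOMCl, i-Pr2NEt, CH2Cl2, 0 °C) should give 2,6-dimethoxy-4-(methoxymethoxy)phenol F1. Its only free, flanked oxygen is then arylated with 14 (Cs2CO3, DMSO, 120 °C) to 4-[2,6-dimethoxy-4-(methoxymethoxy)phenoxy]-2,6-dimethoxy-3-(3,4,5-trimethoxyphenoxy)benzaldehyde F2. Acidic methanolysis (HCl, MeOH, rt, aqueous work-up) frees 4-(4-hydroxy-2,6-dimethoxyphenoxy)-2,6-dimethoxy-3-(3,4,5-trimethoxyphenoxy)benzaldehyde F3. A separate substitution of 8 by the unflanked phenoxide of F3 (Cs2CO3, DMSO, 100 °C) rejoins the route at 18.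

Step 12. Ether cleavage at twelve sites may stop short, and the free polyphenol may be lost to air oxidation during purification. The fallback sets out from 20. After the BBr3 treatment the crude product is not isolated but acetylated (Ac2O, pyridine, rt) to the tetradecaacetate of 21 F4. This stable derivative can be chromatographed free of partly methylated material. Acid-catalysed transesterification in degassed methanol (HCl from AcCl, rt) then returns to the route at 21.

Step 5. The doubly ortho-substituted, easily oxidised phenol 6 may be consumed oxidatively, and slow C–O bond formation at copper may lead to hydrodeiodination of 5. The fallback sets out from 5 and reverses the roles of the partners. Iodine–magnesium exchange (i-PrMgCl·LiCl, THF, −20 °C), trapping with B(OMe)3 and oxidation (H2O2, NaOH) should give 5-(1,3-dioxolan-2-yl)-2-fluoro-3,4-dimethoxyphenol F5. This less hindered, less oxidisable phenol is coupled with commercial 2-iodo-1,3,5-trimethoxybenzene (CuI, picolinic acid, K3PO4, DMSO, 100 °C), rejoining the route at 7, which the acidic work-up of step 5 converts into 8.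

Further compounds
F1 | step 10 | 2,6-dimethoxy-4-(methoxymethoxy)phenol | COCOc1cc(OC)c(O)c(OC)c1
F2 | step 10 | 4-[2,6-dimethoxy-4-(methoxymethoxy)phenoxy]-2,6-dimethoxy-3-(3,4,5-trimethoxyphenoxy)benzaldehyde | COCOc1cc(OC)c(Oc2cc(OC)c(C=O)c(OC)c2Oc2cc(OC)c(OC)c(OC)c2)c(OC)c1
F3 | step 10 | 4-(4-hydroxy-2,6-dimethoxyphenoxy)-2,6-dimethoxy-3-(3,4,5-trimethoxyphenoxy)benzaldehyde | Oc1cc(OC)c(Oc2cc(OC)c(C=O)c(OC)c2Oc2cc(OC)c(OC)c(OC)c2)c(OC)c1
F4 | step 12 | tetradecaacetate of 21 | CC(=O)Oc1cc(OC(C)=O)c(Oc2cc(OC(C)=O)c(OC(C)=O)c(OC(C)=O)c2Oc2cc(OC(C)=O)c(Oc3cc(OC(C)=O)c(OC(C)=O)c(OC(C)=O)c3Oc3cc(OC(C)=O)c(OC(C)=O)c(OC(C)=O)c3)c(OC(C)=O)c2)c(OC(C)=O)c1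
F5 | step 5 | 5-(1,3-dioxolan-2-yl)-2-fluoro-3,4-dimethoxyphenol | COc1c(C2OCCO2)cc(O)c(F)c1OC
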